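**Retrosynthetic overview**
1. Target ⇐ tris-silyl macrocycle ⇐ three-component Passerini macrocyclisation of butanal with a C1–C24 ω-isocyano acid: the isocyanide carbon serves as a carbamoyl-anion equivalent and forms the Cα–C(=O) bond, the ester, the amide and the Cα centre at once.
2. Seco chain ⇐ C17–C18 B-alkyl Suzuki coupling of fragment 1 (C1–C17 bromodiene ester) with fragment 2 (C18–C24 vinyl tris-silyl ether formamide).
3. Fragment 1 ⇐ (E)-2-bromo-1-iodo-3-methoxypropene (C16, C17, CH2OMe) + C1–C15 alkenylboronate, itself from (R)-β-citronellene (C10–C14), 1-bromo-4-chlorobutane (C6–C9), desymmetrised meso-2,4-dimethylglutaric anhydride (C1–C5) and vinyl-Bpin (C15).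
4. Fragment 2 ⇐ ethyl (S)-4-chloro-3-hydroxybutanoate (C21–C24, C23 centre) + γ-silylallylboration/oxidation (C18–C20, anti C20/C21 diol).
5. Ring order: the single 28-membered ring is closed in the penultimate step; the last step is global desilylation.

Notation: TBS = tert-butyldimethylsilyl, Ipc = isopinocampheyl, Bpin = pinacolatoboryl; the chain is numbered C1 (ester carbonyl) to C24 (CH2N), and Cα is the carbinol carbon of the 2-hydroxypentanoyl unit.
Assumption: the catalysts and reagent named in steps 4, 14 and 20 are taken to give the configurations drawn (step 14 by analogy with the parent allylborane); if a model run shows the opposite sense, the mirror-image or pseudo-enantiomeric one is used and nothing else changes.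

**Route**

Step 1
Reactants: 1 (R)-β-citronellene [(3R)-3,7-dimethylocta-1,6-diene]
Product: 3 (R)-4-methylhex-5-en-1-ol, via (R)-4-methylhex-5-enal 2 (not isolated)
Conditions: O3 (1.0 equiv, Sudan Red 7B end-point), CH2Cl2/MeOH, −78 °C; then NaBH4 (excess), −78 to 0 °C
Reagents that add atoms: ozone, [O-][O+]=O
Why: Chemoselective ozonolysis–reduction: ozone attacks the electron-rich trisubstituted alkene much faster than the vinyl group, and the C13 centre comes unchanged from the chiral pool.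

Step 2
Reactants: 3 (R)-4-methylhex-5-en-1-ol
Product: 4 (R)-4-methylhex-5-en-1-yl 4-methylbenzenesulfonate
Conditions: TsCl, Et3N, DMAP (cat.), CH2Cl2, 0 °C to rt
Reagents that add atoms: 4-toluenesulfonyl chloride, Cc1ccc(cc1)S(Cl)(=O)=O
Why: Standard sulfonylation of a primary alcohol to give a leaving group for the copper-catalysed coupling.

Step 3
Reactants: 4 (R)-4-methylhex-5-en-1-yl 4-methylbenzenesulfonate; 5 1-bromo-4-chlorobutane
Product: 7 (R)-10-chloro-3-methyldec-1-ene, via 4-chlorobutylmagnesium bromide 6 (not isolated)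
Conditions: 5, Mg, THF, 30 °C; then 4, Li2CuCl4 (3 mol %), THF, −20 to 0 °C
Reagents that add atoms: none
Why: Copper-catalysed sp3–sp3 Grignard cross-coupling (Kochi–Schlosser type); Mg inserts into C–Br and leaves C–Cl, the alkene and the stereocentre untouched.

Step 4
Reactants: 8 meso-2,4-dimethylglutaric anhydride [(3R,5S)-3,5-dimethyloxane-2,6-dione]
Product: 9 (2R,4S)-5-methoxy-2,4-dimethyl-5-oxopentanoic acid
Conditions: MeOH (10 equiv), (DHQD)2AQN (10 mol %), Et2O, −30 °C
Reagents that add atoms: methanol, CO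
Why: Cinchona-alkaloid-catalysed enantioselective methanolysis (desymmetrisation) of the meso anhydride, in which general-base delivery of MeOH to one enantiotopic carbonyl fixes the future C2 and C4 methyl centres (syn) in one operation.

Step 5
Reactants: 9 (2R,4S)-5-methoxy-2,4-dimethyl-5-oxopentanoic acid
Product: 10 methyl (2S,4R)-5-hydroxy-2,4-dimethylpentanoate
Conditions: BH3·SMe2 (1.2 equiv), THF, 0 °C to rt; H2O quench; used at once
Reagents that add atoms: none
Why: Chemoselective borane reduction of the free acid in the presence of the methyl ester leaves both centres untouched; the hydroxy ester is iodinated immediately to forestall δ-lactonisation.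

Step 6
Reactants: 10 methyl (2S,4R)-5-hydroxy-2,4-dimethylpentanoate
Product: 11 methyl (2S,4R)-5-iodo-2,4-dimethylpentanoate
Conditions: I2, PPh3, imidazole, CH2Cl2, 0 °C to rt
Reagents that add atoms: iodine, II
Why: Appel-type iodination of the primary alcohol under neutral conditions, with no risk to either stereocentre.

Step 7
Reactants: 7 (R)-10-chloro-3-methyldec-1-ene; 11 methyl (2S,4R)-5-iodo-2,4-dimethylpentanoate
Product: 13 methyl (2S,4S,13R)-2,4,13-trimethylpentadec-14-enoate, via (R)-(8-methyldec-9-en-1-yl)magnesium chloride 12 (not isolated)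
Conditions: 7, Mg, THF, 60 °C; then 11, Li2CuCl4 (5 mol %), NMP (4 equiv), THF, −20 to 0 °C
Reagents that add atoms: none
Why: Copper-catalysed alkyl–alkyl Grignard coupling, where substitution of the primary iodide outruns addition to the hindered ester at low temperature with NMP; C4 becomes S only by a CIP priority change.

Step 8
Reactants: 13 methyl (2S,4S,13R)-2,4,13-trimethylpentadec-14-enoate; 14 vinylboronic acid pinacol ester
Product: 15 methyl (2S,4S,13R,14E)-2,4,13-trimethyl-15-(Bpin)pentadec-14-enoate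
Conditions: 14 (3 equiv), second-generation Hoveyda–Grubbs catalyst (5 mol %), CH2Cl2, 40 °C
Reagents that add atoms: none
Why: Olefin cross-metathesis with vinyl-Bpin; the allylic methyl branch enforces high E selectivity and is not epimerisable under these conditions.

Step 9
Reactants: 16 methyl propargyl ether (3-methoxyprop-1-yne)
Product: 17 (E)-2-bromo-1-iodo-3-methoxyprop-1-ene
Conditions: IBr (1.05 equiv), CH2Cl2, −78 to −20 °C, dark
Reagents that add atoms: iodine monobromide, IBr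
Why: Anti iodobromination of a terminal alkyne via the iodonium ion, with bromide opening at the internal carbon, places I at C16 and Br at C17 trans to each other.

Step 10
Reactants: 15 methyl (2S,4S,13R,14E)-2,4,13-trimethyl-15-(Bpin)pentadec-14-enoate; 17 (E)-2-bromo-1-iodo-3-methoxyprop-1-ene
Product: 18 methyl (2S,4S,13R,14E,16E)-17-bromo-18-methoxy-2,4,13-trimethyloctadeca-14,16-dienoate
Conditions: 17 (1.3 equiv), Pd(PPh3)4 (5 mol %), TlOEt (1.5 equiv), THF/H2O 3:1, rt
Reagents that add atoms: none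
Why: Suzuki–Miyaura coupling that is chemoselective for C–I over the internal C–Br and proceeds with retention at both alkenes, so C15 ends cis to CH2OMe and trans to Br.

Step 11
Reactants: 19 ethyl (S)-4-chloro-3-hydroxybutanoate
Product: 20 ethyl (S)-4-azido-3-hydroxybutanoate
Conditions: NaN3 (2 equiv), DMF, 90 °C
Reagents that add atoms: sodium azide, [Na+].[N-]=[N+]=[N-]
Why: SN2 displacement at the primary carbon (directly or through the transient epoxide) does not touch the C23 carbinol centre, which comes from the chiral pool.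

Step 12
Reactants: 20 ethyl (S)-4-azido-3-hydroxybutanoate
Product: 21 ethyl (S)-4-azido-3-(TBSO)butanoate
Conditions: TBSCl, imidazole, DMF, rt
Reagents that add atoms: tert-butyldimethylsilyl chloride, CC(C)(C)[Si](C)(C)Cl
Why: Standard silylation of the secondary alcohol prevents retro-aldol and elimination chemistry in the next steps.

Step 13
Reactants: 21 ethyl (S)-4-azido-3-(TBSO)butanoate
Product: 22 (S)-4-azido-3-(TBSO)butanal
Conditions: i-Bu2AlH (1.1 equiv), CH2Cl2, −78 °C; aq. KNaC4H4O6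
Reagents that add atoms: none
Why: Partial reduction of the ester through the tetrahedral aluminium hemiacetal, stable at −78 °C; the azide is inert at this temperature.

Step 14
Reactants: 22 (S)-4-azido-3-(TBSO)butanal; 23 allyl(diisopropylamino)dimethylsilane
Product: 26 (3R,4S,6S)-7-azido-6-(TBSO)hept-1-ene-3,4-diol, via (E)-γ-silylallyl-diisopinocampheylborane 24 (not isolated), via diisopinocampheylborinate adduct 25 (not isolated)
Conditions: 23, n-BuLi, TMEDA, Et2O, 0 °C; (+)-Ipc2BOMe [from (−)-α-pinene], −78 °C; BF3·OEt2; then 22, −78 °C, 4 h; then KF, KHCO3, H2O2, THF/MeOH, rt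
Reagents that add atoms: hydrogen peroxide, OO
Why: γ-Silylallylboration followed by Tamao–Fleming oxidation: the chair transition state of the (E)-reagent gives the anti relationship, the Ipc groups direct Re-face attack to set C21 (S) and hence C20 (R), and C–Si oxidation proceeds with retention.

Step 15
Reactants: 26 (3R,4S,6S)-7-azido-6-(TBSO)hept-1-ene-3,4-diol
Product: 27 (3R,4S,6S)-7-azido-3,4,6-tris(TBSO)hept-1-ene
Conditions: TBSOTf (2.4 equiv), 2,6-lutidine, CH2Cl2, −40 to 0 °C
Reagents that add atoms: tert-butyldimethylsilyl trifluoromethanesulfonate, CC(C)(C)[Si](C)(C)OS(=O)(=O)C(F)(F)F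
Why: Exhaustive silylation with the silyl triflate gives one uniform protecting-group set that is removed in a single final operation.

Step 16
Reactants: 27 (3R,4S,6S)-7-azido-3,4,6-tris(TBSO)hept-1-ene
Product: 29 N-[(2S,4S,5R)-2,4,5-tris(TBSO)hept-6-en-1-yl]formamide, via primary amine 28 (not isolated)
Conditions: PPh3, THF/H2O, 50 °C; evaporate; HCO2Et, 55 °C
Reagents that add atoms: ethyl formate, CCOC=O
Why: Staudinger reduction followed by N-formylation with a formate ester installs the isocyanide precursor before any palladium chemistry, under neutral conditions that spare the silyl ethers and the alkene.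

Step 17
Reactants: 29 N-[(2S,4S,5R)-2,4,5-tris(TBSO)hept-6-en-1-yl]formamide; 18 methyl (2S,4S,13R,14E,16E)-17-bromo-18-methoxy-2,4,13-trimethyloctadeca-14,16-dienoate
Product: 31 methyl (2S,4S,13R,14E,16Z,20R,21S,23S)-20,21,23-tris(TBSO)-24-formamido-17-(methoxymethyl)-2,4,13-trimethyltetracosa-14,16-dienoate, via B-alkyl-9-BBN borane 30 (not isolated)
Conditions: 29 (1.2 equiv), 9-BBN-H (2.5 equiv), THF, rt; then 18, PdCl2(dppf) (10 mol %), AsPh3, Cs2CO3, DMF/THF/H2O, rt
Reagents that add atoms: none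
Why: Anti-Markovnikov hydroboration of the terminal alkene and B-alkyl Suzuki–Miyaura coupling with retention at the alkenyl bromide join the fragments at C17–C18 and fix the trisubstituted alkene geometry (C18 trans to C15).

Step 18
Reactants: 31 seco formamide methyl ester
Product: 32 methyl (2S,4S,13R,14E,16Z,20R,21S,23S)-20,21,23-tris(TBSO)-24-isocyano-17-(methoxymethyl)-2,4,13-trimethyltetracosa-14,16-dienoate
Conditions: POCl3, Et3N, CH2Cl2, −40 to 0 °C
Reagents that add atoms: none
Why: Ugi-type dehydration of the N-monosubstituted formamide under basic conditions gives the isocyanide without touching the silyl ethers, the allylic ether or the diene.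

Step 19
Reactants: 32 seco isocyanide methyl ester
Product: 34 (2S,4S,13R,14E,16Z,20R,21S,23S)-20,21,23-tris(TBSO)-24-isocyano-17-(methoxymethyl)-2,4,13-trimethyltetracosa-14,16-dienoic acid, via lithium carboxylate 33 (not isolated)
Conditions: LiOH (5 equiv), THF/MeOH/H2O, 35 °C; then aq. NaH2PO4 to pH 6, 0 °C; used at once
Reagents that add atoms: lithium hydroxide, [Li+].[OH-]
Why: Saponification: isocyanides and silyl ethers are stable to aqueous base, and the mildly buffered acidification avoids acid hydrolysis of the isocyanide and epimerisation at C2.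

Step 20
Reactants: 34 seco ω-isocyano acid; 35 butanal
Product: 37 (2S,6S,8S,9R,12Z,14E,16R,25S,27S)-6,8,9-tris(TBSO)-12-(methoxymethyl)-16,25,27-trimethyl-2-propyl-1-oxa-4-azacyclooctacosa-12,14-diene-3,28-dione, via cyclic O-acyl imidate 36 (not isolated)
Conditions: 34 added over 24 h (syringe pump) to 35 (10 equiv), (R)-TRIP [(R)-3,3′-bis(2,4,6-triisopropylphenyl)-1,1′-binaphthyl-2,2′-diyl hydrogen phosphate] (20 mol %), 4 Å MS, CHCl3, rt, final 1 mM; then 12 h
Reagents that add atoms: none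
Why: Proposed new method: the isocyanide carbon acts as a carbamoyl-anion equivalent and attacks butanal activated in a hydrogen-bonded complex of the chiral phosphoric acid with the substrate carboxylic acid, the tethered carboxylate traps the nitrilium ion as the 27-membered acyl imidate 36, and O→O acyl (Mumm) transfer expands it to the 28-membered depsi-lactam, so one operation forms the Cα–C(=O) bond, the ester, the amide, the ring and the (S)-Cα centre by catalyst-controlled face selection, while slow addition keeps the bifunctional substrate dilute and the aldehyde and catalyst concentrated; the closest known reaction types are the phosphoric-acid-catalysed enantioselective three-component Passerini reaction of aliphatic aldehydes and the Passerini ring closure of α-isocyano-ω-carboxylic acids.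

Step 21
Reactants: 37 tris-TBS macrocycle
Product: 38 CNP0511044.2, (2S,6S,8S,9R,12Z,14E,16R,25S,27S)-6,8,9-trihydroxy-12-(methoxymethyl)-16,25,27-trimethyl-2-propyl-1-oxa-4-azacyclooctacosa-12,14-diene-3,28-dione
Conditions: HF·pyridine, pyridine, THF, 0 °C to rt
Reagents that add atoms: none
Why: Buffered fluoride-mediated global desilylation removes all three silyl ethers without base, so the α-acyloxy amide, the allylic methyl ether and the diene survive and no stereocentre is touched.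

**Compound list**
1 | (R)-β-citronellene, (3R)-3,7-dimethylocta-1,6-diene | C=C[C@H](C)CCC=C(C)C | starting material
2 | (R)-4-methylhex-5-enal | C=C[C@H](C)CCC=O | intermediate (not isolated)
3 | (R)-4-methylhex-5-en-1-ol | C=C[C@H](C)CCCO | intermediate
4 | (R)-4-methylhex-5-en-1-yl 4-methylbenzenesulfonate | C=C[C@H](C)CCCOS(=O)(=O)c1ccc(C)cc1 | intermediate
5 | 1-bromo-4-chlorobutane | ClCCCCBr | starting material
6 | 4-chlorobutylmagnesium bromide | ClCCCC[Mg]Br | intermediate (not isolated)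
7 | (R)-10-chloro-3-methyldec-1-ene | C=C[C@H](C)CCCCCCCCl | intermediate
8 | meso-2,4-dimethylglutaric anhydride, (3R,5S)-3,5-dimethyloxane-2,6-dione | C[C@H]1C[C@@H](C)C(=O)OC1=O | starting material
9 | (2R,4S)-5-methoxy-2,4-dimethyl-5-oxopentanoic acid | COC(=O)[C@@H](C)C[C@@H](C)C(=O)O | intermediate
10 | methyl (2S,4R)-5-hydroxy-2,4-dimethylpentanoate | COC(=O)[C@@H](C)C[C@@H](C)CO | intermediate
11 | methyl (2S,4R)-5-iodo-2,4-dimethylpentanoate | COC(=O)[C@@H](C)C[C@@H](C)CI | intermediate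
12 | (R)-(8-methyldec-9-en-1-yl)magnesium chloride | C=C[C@H](C)CCCCCCC[Mg]Cl | intermediate (not isolated)
13 | methyl (2S,4S,13R)-2,4,13-trimethylpentadec-14-enoate | COC(=O)[C@@H](C)C[C@@H](C)CCCCCCCC[C@@H](C)C=C | intermediate
14 | vinylboronic acid pinacol ester, 2-ethenyl-4,4,5,5-tetramethyl-1,3,2-dioxaborolane | C=CB1OC(C)(C)C(C)(C)O1 | starting material
15 | methyl (2S,4S,13R,14E)-2,4,13-trimethyl-15-(4,4,5,5-tetramethyl-1,3,2-dioxaborolan-2-yl)pentadec-14-enoate | COC(=O)[C@@H](C)C[C@@H](C)CCCCCCCC[C@@H](C)/C=C/B1OC(C)(C)C(C)(C)O1 | intermediate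
16 | methyl propargyl ether, 3-methoxyprop-1-yne | COCC#C | starting material
17 | (E)-2-bromo-1-iodo-3-methoxyprop-1-ene | COC/C(Br)=C\I | intermediate
18 | methyl (2S,4S,13R,14E,16E)-17-bromo-18-methoxy-2,4,13-trimethyloctadeca-14,16-dienoate | COC(=O)[C@@H](C)C[C@@H](C)CCCCCCCC[C@@H](C)/C=C/C=C(\COC)Br | intermediate
19 | ethyl (S)-4-chloro-3-hydroxybutanoate | CCOC(=O)C[C@H](O)CCl | starting material
20 | ethyl (S)-4-azido-3-hydroxybutanoate | CCOC(=O)C[C@H](O)CN=[N+]=[N-] | intermediate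
21 | ethyl (S)-4-azido-3-[(tert-butyldimethylsilyl)oxy]butanoate | CCOC(=O)C[C@H](O[Si](C)(C)C(C)(C)C)CN=[N+]=[N-] | intermediate
22 | (S)-4-azido-3-[(tert-butyldimethylsilyl)oxy]butanal | O=CC[C@H](O[Si](C)(C)C(C)(C)C)CN=[N+]=[N-] | intermediate
23 | allyl(diisopropylamino)dimethylsilane | C=CC[Si](C)(C)N(C(C)C)C(C)C | starting material
24 | {(E)-3-[(diisopropylamino)dimethylsilyl]prop-2-en-1-yl}bis[(1S,2R,3S,5S)-isopinocampheyl]borane (Ipc groups from (−)-α-pinene) | CC(C)N(C(C)C)[Si](C)(C)/C=C/CB([C@H]1C[C@H]2C[C@@H]([C@@H]1C)C2(C)C)[C@H]1C[C@H]2C[C@@H]([C@@H]1C)C2(C)C | intermediate (not isolated)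
25 | diisopinocampheylborinate of (3R,4S,6S)-7-azido-6-(TBSO)-3-[(diisopropylamino)dimethylsilyl]hept-1-en-4-ol | C=C[C@@H]([Si](C)(C)N(C(C)C)C(C)C)[C@@H](OB([C@H]1C[C@H]2C[C@@H]([C@@H]1C)C2(C)C)[C@H]1C[C@H]2C[C@@H]([C@@H]1C)C2(C)C)C[C@H](O[Si](C)(C)C(C)(C)C)CN=[N+]=[N-] | intermediate (not isolated)
26 | (3R,4S,6S)-7-azido-6-[(tert-butyldimethylsilyl)oxy]hept-1-ene-3,4-diol | C=C[C@@H](O)[C@@H](O)C[C@H](O[Si](C)(C)C(C)(C)C)CN=[N+]=[N-] | intermediate
27 | (3R,4S,6S)-7-azido-3,4,6-tris[(tert-butyldimethylsilyl)oxy]hept-1-ene | C=C[C@@H](O[Si](C)(C)C(C)(C)C)[C@@H](O[Si](C)(C)C(C)(C)C)C[C@H](O[Si](C)(C)C(C)(C)C)CN=[N+]=[N-] | intermediate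
28 | (2S,4S,5R)-2,4,5-tris[(tert-butyldimethylsilyl)oxy]hept-6-en-1-amine | C=C[C@@H](O[Si](C)(C)C(C)(C)C)[C@@H](O[Si](C)(C)C(C)(C)C)C[C@H](O[Si](C)(C)C(C)(C)C)CN | intermediate (not isolated)
29 | N-[(2S,4S,5R)-2,4,5-tris[(tert-butyldimethylsilyl)oxy]hept-6-en-1-yl]formamide | C=C[C@@H](O[Si](C)(C)C(C)(C)C)[C@@H](O[Si](C)(C)C(C)(C)C)C[C@H](O[Si](C)(C)C(C)(C)C)CNC=O | intermediate
30 | N-[(2S,4S,5R)-7-(9-borabicyclo[3.3.1]nonan-9-yl)-2,4,5-tris[(tert-butyldimethylsilyl)oxy]heptyl]formamide | C1CC2CCCC(C1)B2CC[C@@H](O[Si](C)(C)C(C)(C)C)[C@@H](O[Si](C)(C)C(C)(C)C)C[C@H](O[Si](C)(C)C(C)(C)C)CNC=O | intermediate (not isolated)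
31 | methyl (2S,4S,13R,14E,16Z,20R,21S,23S)-20,21,23-tris[(tert-butyldimethylsilyl)oxy]-24-formamido-17-(methoxymethyl)-2,4,13-trimethyltetracosa-14,16-dienoate | COC(=O)[C@@H](C)C[C@@H](C)CCCCCCCC[C@@H](C)/C=C/C=C(\COC)CC[C@@H](O[Si](C)(C)C(C)(C)C)[C@@H](O[Si](C)(C)C(C)(C)C)C[C@H](O[Si](C)(C)C(C)(C)C)CNC=O | intermediate
32 | methyl (2S,4S,13R,14E,16Z,20R,21S,23S)-20,21,23-tris[(tert-butyldimethylsilyl)oxy]-24-isocyano-17-(methoxymethyl)-2,4,13-trimethyltetracosa-14,16-dienoate | COC(=O)[C@@H](C)C[C@@H](C)CCCCCCCC[C@@H](C)/C=C/C=C(\COC)CC[C@@H](O[Si](C)(C)C(C)(C)C)[C@@H](O[Si](C)(C)C(C)(C)C)C[C@H](O[Si](C)(C)C(C)(C)C)C[N+]#[C-] | intermediate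
33 | lithium (2S,4S,13R,14E,16Z,20R,21S,23S)-20,21,23-tris[(tert-butyldimethylsilyl)oxy]-24-isocyano-17-(methoxymethyl)-2,4,13-trimethyltetracosa-14,16-dienoate | [Li+].[O-]C(=O)[C@@H](C)C[C@@H](C)CCCCCCCC[C@@H](C)/C=C/C=C(\COC)CC[C@@H](O[Si](C)(C)C(C)(C)C)[C@@H](O[Si](C)(C)C(C)(C)C)C[C@H](O[Si](C)(C)C(C)(C)C)C[N+]#[C-] | intermediate (not isolated)
34 | (2S,4S,13R,14E,16Z,20R,21S,23S)-20,21,23-tris[(tert-butyldimethylsilyl)oxy]-24-isocyano-17-(methoxymethyl)-2,4,13-trimethyltetracosa-14,16-dienoic acid | OC(=O)[C@@H](C)C[C@@H](C)CCCCCCCC[C@@H](C)/C=C/C=C(\COC)CC[C@@H](O[Si](C)(C)C(C)(C)C)[C@@H](O[Si](C)(C)C(C)(C)C)C[C@H](O[Si](C)(C)C(C)(C)C)C[N+]#[C-] | intermediate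
35 | butanal | CCCC=O | starting material
36 | 27-membered cyclic O-acyl imidate: the C1 carboxylate oxygen is bonded to the former isocyanide carbon, which is C=N-bonded to C24 and carries the (S)-1-hydroxybutyl group | O1C(=O)[C@@H](C)C[C@@H](C)CCCCCCCC[C@@H](C)/C=C/C=C(\COC)CC[C@@H](O[Si](C)(C)C(C)(C)C)[C@@H](O[Si](C)(C)C(C)(C)C)C[C@H](O[Si](C)(C)C(C)(C)C)CN=C1[C@@H](O)CCC | intermediate (not isolated)
37 | (2S,6S,8S,9R,12Z,14E,16R,25S,27S)-6,8,9-tris[(tert-butyldimethylsilyl)oxy]-12-(methoxymethyl)-16,25,27-trimethyl-2-propyl-1-oxa-4-azacyclooctacosa-12,14-diene-3,28-dione | CCC[C@@H]1OC(=O)[C@@H](C)C[C@@H](C)CCCCCCCC[C@@H](C)/C=C/C=C(\COC)CC[C@@H](O[Si](C)(C)C(C)(C)C)[C@@H](O[Si](C)(C)C(C)(C)C)C[C@H](O[Si](C)(C)C(C)(C)C)CNC1=O | intermediate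
38 | CNP0511044.2, (2S,6S,8S,9R,12Z,14E,16R,25S,27S)-6,8,9-trihydroxy-12-(methoxymethyl)-16,25,27-trimethyl-2-propyl-1-oxa-4-azacyclooctacosa-12,14-diene-3,28-dione | CCC[C@@H]1OC(=O)[C@@H](C)C[C@@H](C)CCCCCCCC[C@@H](C)/C=C/C=C(\COC)CC[C@@H](O)[C@@H](O)C[C@H](O)CNC1=O | target

**Step count**
Total: 21 steps. Longest linear sequence: 11 steps (1 → 3 → 4 → 7 → 13 → 15 → 18 → 31 → 32 → 34 → 37 → 38; the sequence from 19 is equally long).

**Three steps most likely to fail, with fallbacks**

Step 20 (Passerini macrocyclisation). The risks are oligomerisation or a very slow reaction at high dilution, and incomplete catalyst control at Cα. The fallback takes Cα from the chiral pool and closes the ring by macrolactonisation; it sets out from 27 and comes back at 37. Staudinger reduction of 27 gives amine 28, which is coupled (EDC·HCl, HOBt, CH2Cl2) with commercial (S)-2-hydroxypentanoic acid to the hydroxy amide F1. Hydroboration with 9-BBN-H gives the alkylborane F2, which is coupled with 18 under the step 17 conditions to the seco hydroxy ester F3. Me3SnOH (1,2-dichloroethane, 70 °C) gives the seco hydroxy acid F4, and Yamaguchi lactonisation (2,4,6-trichlorobenzoyl chloride, Et3N, then DMAP, toluene, 1 mM) gives 37.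

Step 17 (B-alkyl Suzuki coupling at the hindered 2-bromodiene). The risks are slow oxidative addition or transmetalation and protodeboronation. The fallback replaces boron by zinc (Negishi coupling); it sets out from 29 and comes back at 31. Borane 30, made as in step 17, is oxidised (NaOH, H2O2) to the primary alcohol F5 and converted (I2, PPh3, imidazole) into the primary iodide F6. Zinc insertion (Zn, LiCl, THF) gives the alkylzinc iodide F7, and coupling with 18 (Pd(OAc)2, SPhos, THF/NMP, rt) gives 31.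

Step 10 (chemoselective coupling of the bromo-iodo alkene). The risks are loss of the β-bromine from the alkenylpalladium intermediate and double coupling. The fallback is a 1,1-dibromoalkene route that needs neither 17 nor 18 and also replaces steps 8, 9 and 17; it sets out from 13 and comes back at 31. Cross-metathesis of 13 with crotonaldehyde (second-generation Hoveyda–Grubbs catalyst, CH2Cl2, 40 °C) gives the (E)-enal F8, and Corey–Fuchs olefination (CBr4, PPh3, CH2Cl2, 0 °C) gives the 1,1-dibromodiene F9. Trans-selective B-alkyl Suzuki coupling with borane 30 (PdCl2(dppf), AsPh3, Cs2CO3, DMF/H2O) replaces the bromine trans to C15 and gives the (16Z)-17-bromo seco formamide F10. Stille coupling with Bu3SnCH2OMe (Pd(PPh3)4, LiCl, DMF, 80 °C) then installs the methoxymethyl group with retention and gives 31.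

**Further compounds**
F1 | step 20 | (2S)-2-hydroxy-N-[(2S,4S,5R)-2,4,5-tris[(tert-butyldimethylsilyl)oxy]hept-6-en-1-yl]pentanamide | C=C[C@@H](O[Si](C)(C)C(C)(C)C)[C@@H](O[Si](C)(C)C(C)(C)C)C[C@H](O[Si](C)(C)C(C)(C)C)CNC(=O)[C@@H](O)CCC
F2 | step 20 | (2S)-N-[(2S,4S,5R)-7-(9-borabicyclo[3.3.1]nonan-9-yl)-2,4,5-tris[(tert-butyldimethylsilyl)oxy]heptyl]-2-hydroxypentanamide | C1CC2CCCC(C1)B2CC[C@@H](O[Si](C)(C)C(C)(C)C)[C@@H](O[Si](C)(C)C(C)(C)C)C[C@H](O[Si](C)(C)C(C)(C)C)CNC(=O)[C@@H](O)CCC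
F3 | step 20 | methyl (2S,4S,13R,14E,16Z,20R,21S,23S)-20,21,23-tris[(tert-butyldimethylsilyl)oxy]-24-[(2S)-2-hydroxypentanamido]-17-(methoxymethyl)-2,4,13-trimethyltetracosa-14,16-dienoate | COC(=O)[C@@H](C)C[C@@H](C)CCCCCCCC[C@@H](C)/C=C/C=C(\COC)CC[C@@H](O[Si](C)(C)C(C)(C)C)[C@@H](O[Si](C)(C)C(C)(C)C)C[C@H](O[Si](C)(C)C(C)(C)C)CNC(=O)[C@@H](O)CCC
F4 | step 20 | (2S,4S,13R,14E,16Z,20R,21S,23S)-20,21,23-tris[(tert-butyldimethylsilyl)oxy]-24-[(2S)-2-hydroxypentanamido]-17-(methoxymethyl)-2,4,13-trimethyltetracosa-14,16-dienoic acid | OC(=O)[C@@H](C)C[C@@H](C)CCCCCCCC[C@@H](C)/C=C/C=C(\COC)CC[C@@H](O[Si](C)(C)C(C)(C)C)[C@@H](O[Si](C)(C)C(C)(C)C)C[C@H](O[Si](C)(C)C(C)(C)C)CNC(=O)[C@@H](O)CCC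
F5 | step 17 | N-[(2S,4S,5R)-2,4,5-tris[(tert-butyldimethylsilyl)oxy]-7-hydroxyheptyl]formamide | OCC[C@@H](O[Si](C)(C)C(C)(C)C)[C@@H](O[Si](C)(C)C(C)(C)C)C[C@H](O[Si](C)(C)C(C)(C)C)CNC=O
F6 | step 17 | N-[(2S,4S,5R)-2,4,5-tris[(tert-butyldimethylsilyl)oxy]-7-iodoheptyl]formamide | ICC[C@@H](O[Si](C)(C)C(C)(C)C)[C@@H](O[Si](C)(C)C(C)(C)C)C[C@H](O[Si](C)(C)C(C)(C)C)CNC=O
F7 | step 17 | [(3R,4S,6S)-3,4,6-tris[(tert-butyldimethylsilyl)oxy]-7-formamidoheptyl]zinc iodide | I[Zn]CC[C@@H](O[Si](C)(C)C(C)(C)C)[C@@H](O[Si](C)(C)C(C)(C)C)C[C@H](O[Si](C)(C)C(C)(C)C)CNC=O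
F8 | step 10 | methyl (2S,4S,13R,14E)-2,4,13-trimethyl-16-oxohexadec-14-enoate | COC(=O)[C@@H](C)C[C@@H](C)CCCCCCCC[C@@H](C)/C=C/C=O
F9 | step 10 | methyl (2S,4S,13R,14E)-17,17-dibromo-2,4,13-trimethylheptadeca-14,16-dienoate | COC(=O)[C@@H](C)C[C@@H](C)CCCCCCCC[C@@H](C)/C=C/C=C(Br)Br
F10 | step 10 | methyl (2S,4S,13R,14E,16Z,20R,21S,23S)-17-bromo-20,21,23-tris[(tert-butyldimethylsilyl)oxy]-24-formamido-2,4,13-trimethyltetracosa-14,16-dienoate | COC(=O)[C@@H](C)C[C@@H](C)CCCCCCCC[C@@H](C)/C=C/C=C(\Br)CC[C@@H](O[Si](C)(C)C(C)(C)C)[C@@H](O[Si](C)(C)C(C)(C)C)C[C@H](O[Si](C)(C)C(C)(C)C)CNC=O
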